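## Structural features

The target is a flavanone: benzo ring A is fused to the dihydropyranone ring C (O1, C2, C3, C4, C4a, C8a), and ring B, a 4-hydroxy-2-methoxyphenyl group, sits on C2. Ring A carries a substituent on every carbon except C6: hydroxyls at C5 and C7, the C4 carbonyl on C4a, O1 on C8a, and at C8 the chain C1''H2–C2''H(prenyl)–C3''H(CH3)–C4''H2OH. There are three stereocenters: C2 (S) on ring C, and the vicinal pair C2''/C3'' (R,R) in the chain. The pair is adjacent to each other but too far from C2 for any relay of stereochemical information. Fragile elements are the flavanone itself (base opens ring C by retro-oxa-Michael reaction and scrambles C2), the doubly activated benzylic C2–O1 bond, the trisubstituted alkene (protic acid, electrophiles, boranes) and any open-chain β-hydroxy ketone precursor (retro-aldol, dehydration). The real difficulty is threefold: the fixed order of five different substituents around ring A, the absolute configuration at C2 without a neighbouring control element, and an acyclic methyl/prenyl stereodiad. The key step exploits the fact that O1 joins the C2 carbinol carbon to the fully substituted aromatic carbon C8a. Ring C can therefore be closed by forming the aryl C8a–O1 bond from a C8a–Br bond and a pre-set C2 hydroxyl, and no bond at C2 is made or broken.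

## Logic of the disconnections

**27 to 26.** Only the four acetal C–O bonds of the methoxymethyl groups (three phenolic, one aliphatic) are cut. Free phenols and a free primary alcohol would interfere with the organometallic, basic and oxidising steps, so they are unmasked last. The gain is that every earlier intermediate is a neutral ether. The forward step must cleave the slow aliphatic acetal without adding across the alkene or ionising the C2–O1 bond.

**26 to 25.** No skeletal bond is cut; the C4 carbonyl is traced back to a C4 carbinol. With C4 as a carbinol neither 25 nor its open-chain precursor is a β-oxygenated ketone, so base cannot cause retro-aldol cleavage, dehydration or ring opening at C2. The gain is that ring closure can be run under carbonate base. The demand is a neutral oxidation of a hindered benzylic alcohol that spares the alkene.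

**25 to 24.** The aryl–oxygen bond O1–C8a is cut and ring C opens. This is the strategic cut because the C2–O bond stays intact, so the C2 configuration of 24 is carried into 25 unchanged. The gain is that the bicyclic core becomes an acyclic 1,3-diol on an aryl bromide, which separates the C2 problem from the ring A problem. The demand is a metal-catalysed C–O coupling at a doubly ortho-substituted C–Br bond that outruns β-hydride elimination and engages only the C2 hydroxyl.

**24 to 22.** The C4–H bond is cut (carbinol back to ketone), because the ketone is the direct product of an aldol C–C bond formation. One stereocenter disappears. The forward reduction must not dehydrate the electron-rich benzylic carbinol; syn selectivity is convenient but not essential, since C4 is oxidised again.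

**22 to 17 and 19.** The C2–C3 bond is cut. This divides the molecule into the ring A methyl ketone that already carries the side chain and the ring B aldehyde, and it creates C2 in the same step. The gain is two fragments of similar complexity. The demand is reagent control of the aldehyde face, because the stereocenters of 17 are too remote to help.

**19 to 18.** One phenolic O–CH2 acetal bond is cut, so the aldehyde partner comes from a commercial phenol in one step. The forward step must only alkylate on oxygen.

**17 to 15 and 10 (through 16).** The C8–C1'' bond between ring A and the side chain is cut. It is an sp2–sp3 bond next to a halogen-bearing carbon, and cutting it lets the stereodiad be built on a small acyclic fragment. The demand is a coupling that takes place at C–I and leaves the C–Br bond for the key step, tolerates the methyl ketone, and copes with two ortho substituents.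

**15 back to 11 through 14, 13 and 12.** The C8–I bond, the two acetal O–CH2 bonds (exchanged for methyl ethers in 14 and 13) and the C4a–acetyl bond are cut in turn. The bromine that becomes the leaving group at C8a is present from the start, and both electrophilic substitutions go to the two positions that flank it, each para to one oxygen. The gain is a symmetric commercial arene. The demands are regiocontrol in two successive aromatic substitutions, and exchange of methyl for acetal protection before the acid-sensitive side chain arrives.

**10 back to 6 through 9 and 8.** The C1''–I bond is traced to C1''–OH, then to the acyl–nitrogen bond of an auxiliary, and then the C2''–CH2 bond to the allylic group is cut. Alkylating a chelated imide enolate with a reactive allylic halide is the most reliable way to set C2'', and the auxiliary overrides the weak bias of C3''. The gain is a linear acyl chain with a single stereocenter. The demand is high facial selectivity and a reductive auxiliary removal that leaves the alkene alone.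

**6 back to 1 through 4 and 2.** The acyl–nitrogen bond, the C1''–C2'' bond (carboxyl carbon) and the O–CH2 acetal bond are cut. C3'' then comes from the chiral pool, and the chain is lengthened by one carbon with CO2. The demand is Grignard formation and carboxylation without loss of the acetal or of configuration.

## Other disconnections considered

**Alternative 1:** The cut goes through ring A: the C8–C8a, C6–C7 and C4a–C8a bonds are taken apart, so that ring A is assembled from the side-chain siloxyalkyne A2 and 3-ethoxycyclobut-2-en-1-one A3. In the forward direction, thermolysis would open A3 to a vinylketene. Its [2+2] cycloaddition with A2 (ketene carbon to the alkyne carbon that bears the side chain), four-electron ring opening, six-electron ring closure and tautomerisation would give the phenol A1.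

- In its favour: the order of substituents follows from the mechanism and not from directing effects. The regiochemical question of step 8 and the hindered coupling of step 11 do not arise, and on this point the alternative is better than the chosen plan. The conditions are neutral and thermal, and the three ring A oxygens emerge differentiated.
- Against it here: A1 still lacks C2, C3, C4 and ring B. The acyl group would have to be placed on C4a next to a free hydroxyl by a Friedel–Crafts or Fries-type reaction that the alkene tolerates poorly. Because the C8a oxygen is already present, ring C would be closed by a reversible oxa-Michael addition, which makes C2 the least secure centre. The C5 ethyl ether needs a late Lewis-acid dealkylation, and A2 is several steps from 10.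
- Comparison: structurally this route solves ring A, while the chosen plan solves ring C. Mechanistically it is a pericyclic cascade against a cross-coupling. In step count it is about equal for ring A and longer for the remainder.

**Alternative 2:** The cut removes ring A from a preformed, enantiomerically defined ring C: the C4a–C5 and C8–C8a bonds are disconnected to the bromo dihydropyranone A5 and the bis-silyloxy diene A6. In the forward direction the diene would add across the C5=C6 bond of A5 (pyranone numbering). Its alkyl-bearing nucleophilic terminus bonds to the oxygen-bearing carbon and its ketene acetal carbon to the brominated carbon. Loss of HBr and methanol then aromatises the adduct to A4, in which both ring A hydroxyls are free.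

- In its favour: C2 could be set on a small molecule by a catalytic asymmetric hetero-Diels–Alder reaction of 19, which is a better-controlled entry to this stereocenter than the boron aldol of step 13. Ring A arrives with both oxygens in one step, and A6 is only a few steps from 10 through a β-keto ester, so on paper the sequence is shorter than steps 7 to 15. On both points the alternative is the better one.
- Against it here: the enone of A5 is a vinylogous ester and a weak dienophile. A6 carries a substituent on its reacting terminus and is hydrolytically sensitive. The primary adduct and A4 both have the C2–O1 bond β to a carbonyl, so the eliminations needed for aromatisation can open ring C and erode C2.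
- Comparison: the chosen plan never exposes a C2–O bond β to a carbonyl to base before ring C is closed. The alternative is more convergent but rests on a cycloaddition with an unfavourable electronic and steric match.

**Alternative 3:** The cut removes both ring C bonds at ring A, O1–C8a and C4–C4a, and leads to the ortho-silylaryl triflate A8 and the β-hydroxy ester A9. In the forward direction CsF would generate the C4a–C8a aryne from A8. The oxygen of A9 adds at C8a, directed by the C5 alkoxy group that stabilises negative charge at C4a, and the aryl anion closes on the ester to give A7, which is identical with 26.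

- In its favour: it forms the same O1–C8a bond as the chosen plan and likewise leaves the C2–O bond intact. It reaches the ketone oxidation level directly, so the reduction and oxidation of steps 14 and 16 are not needed. A9 is accessible by asymmetric hydrogenation of a β-keto ester with secure control of configuration. On both step economy from the fragments and control of C2 it is equal to or better than the chosen plan.
- Against it here: A7 would be formed in the presence of fluoride and alkoxide, conditions that can reversibly open ring C and scramble C2. A9 can undergo retro-aldol cleavage or dehydration under the same conditions. The aryl anion may be protonated instead of acylated. C8a is the electronically preferred site but is shielded by the side chain. A8 needs a silylation/triflation sequence on a ring A phenol that is at least as long as steps 7 to 11.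
- Comparison: the chosen plan pays two redox steps to keep every base-sensitive stage away from a β-oxygenated ketone, and the alternative saves them at the price of that exposure.

Key step: step 15

Remarks on the chemistry (assumptions):
- With the carbinol carbons fixed as (2S) and (4R) in flavanone numbering, the open-chain diol 24 is the syn diol, and the flavan-4-ol 25 formed from it has the C2 aryl group and the C4 hydroxyl trans on ring C. The compounds are named on that basis; the C4 configuration has no bearing on the target because C4 becomes a carbonyl carbon.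
- (S)-3-Bromo-2-methylpropan-1-ol, the bromohydrin related to methyl 3-hydroxy-2-methylpropanoate, is taken as a purchasable starting material.
- The antipode of Ipc2BCl named in step 13 is the one expected to direct the enolate to the Si face of the aldehyde; should the sense prove opposite, the mirror-image reagent is used with no other change.

## Route

Step 1
Reactants: 1 (S)-3-bromo-2-methylpropan-1-ol
Product: 2 (S)-1-bromo-3-(methoxymethoxy)-2-methylpropane
Conditions: MOMCl, iPr2NEt, CH2Cl2, 0 °C to rt
Reagents that add atoms: chloromethyl methyl ether, COCCl
Why: O-alkylation of the primary alcohol by the α-chloro ether under amine base (acetal formation); the stereocenter is not involved and the acetal later survives organometallic, basic and hydride conditions.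

Step 2
Reactants: 2 (S)-1-bromo-3-(methoxymethoxy)-2-methylpropane
Product: 4 (R)-4-(methoxymethoxy)-3-methylbutanoic acid, via Grignard reagent 3 (not isolated)
Conditions: Mg, I2 (cat.), THF, 40 °C; CO2, −78 °C to rt; 1 M HCl, 0 °C
Reagents that add atoms: carbon dioxide, O=C=O
Why: Grignard formation and carboxylation add the carbon that becomes C1''; the stereocenter is β to magnesium and the ether oxygen is too remote for elimination, so the configuration is retained (the descriptor changes only through the priority rules).

Step 3
Reactants: 4 (R)-4-(methoxymethoxy)-3-methylbutanoic acid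
Product: 6 (S)-4-benzyl-3-[(R)-4-(methoxymethoxy)-3-methylbutanoyl]oxazolidin-2-one, via mixed pivalic anhydride 5 (not isolated)
Conditions: PivCl, Et3N, THF, −20 °C; then LiCl, (S)-4-benzyloxazolidin-2-one, −20 °C to rt
Reagents that add atoms: (S)-4-benzyloxazolidin-2-one, O=C1N[C@@H](Cc2ccccc2)CO1
Why: N-acylation of the oxazolidinone through a mixed anhydride, with attack at the less hindered acyl carbon; no stereocenter is touched.

Step 4
Reactants: 6 (S)-4-benzyl-3-[(R)-4-(methoxymethoxy)-3-methylbutanoyl]oxazolidin-2-one
Product: 8 (S)-4-benzyl-3-[(2S,3R)-4-(methoxymethoxy)-3-methyl-2-(3-methylbut-2-en-1-yl)butanoyl]oxazolidin-2-one, via sodium enolate 7 (not isolated)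
Conditions: NaN(SiMe3)2, THF, −78 °C; prenyl bromide, −78 to −40 °C
Reagents that add atoms: 1-bromo-3-methylbut-2-ene, CC(C)=CCBr
Why: Evans alkylation: the chelated (Z)-enolate is attacked by the allylic bromide on the face opposite the benzyl group, which sets C2'' under auxiliary control (the same sense as the well-known allylation of the propionyl imide) and overrides the small bias of the adjacent C3'' center.

Step 5
Reactants: 8 (S)-4-benzyl-3-[(2S,3R)-4-(methoxymethoxy)-3-methyl-2-(3-methylbut-2-en-1-yl)butanoyl]oxazolidin-2-one
Product: 9 (2S,3R)-4-(methoxymethoxy)-3-methyl-2-(3-methylbut-2-en-1-yl)butan-1-ol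
Conditions: LiBH4, MeOH (1 equiv), Et2O, 0 °C
Reagents that add atoms: none
Why: Reductive cleavage of the N-acyl oxazolidinone at the exocyclic carbonyl gives the primary alcohol and releases the auxiliary; the borohydride does not touch the alkene or the acetal and no epimerisable carbonyl compound is isolated.

Step 6
Reactants: 9 (2S,3R)-4-(methoxymethoxy)-3-methyl-2-(3-methylbut-2-en-1-yl)butan-1-ol
Product: 10 (5S,6R)-5-(iodomethyl)-7-(methoxymethoxy)-2,6-dimethylhept-2-ene
Conditions: I2, PPh3, imidazole, CH2Cl2, 0 °C to rt
Reagents that add atoms: iodine, II
Why: Appel-type iodination: the alkoxyphosphonium ion is displaced by iodide in an SN2 reaction at the primary carbon, and imidazole buffers the medium so that the acetal and the alkene survive; both stereocenters are untouched.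

Step 7
Reactants: 11 1-bromo-3,5-dimethoxybenzene
Product: 12 1-(2-bromo-4,6-dimethoxyphenyl)ethan-1-one
Conditions: AcCl, AlCl3, CH2Cl2, 0 °C
Reagents that add atoms: acetyl chloride, CC(Cl)=O
Why: Friedel–Crafts acylation at the position para to one methoxy group and ortho to the other (next to bromine), which is preferred over the more crowded position between the two methoxy groups as in formylations and halogenations of this arene; the two such positions are equivalent, so one constitution results.

Step 8
Reactants: 12 1-(2-bromo-4,6-dimethoxyphenyl)ethan-1-one
Product: 13 1-(2-bromo-3-iodo-4,6-dimethoxyphenyl)ethan-1-one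
Conditions: NIS, CF3CO2H (cat.), MeCN, rt
Reagents that add atoms: N-iodosuccinimide, O=C1CCC(=O)N1I
Why: Electrophilic aromatic iodination: C3 is para to the C6 methoxyl and ortho to the C4 methoxyl, whereas the only other free position lies between two methoxy groups and is shielded by the C6 methoxyl, which must turn its methyl group away from the acetyl group; the ring is far more nucleophilic than the enol of the ketone.

Step 9
Reactants: 13 1-(2-bromo-3-iodo-4,6-dimethoxyphenyl)ethan-1-one
Product: 14 1-(2-bromo-4,6-dihydroxy-3-iodophenyl)ethan-1-one
Conditions: BBr3, CH2Cl2, −78 °C to rt; then ice water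
Reagents that add atoms: none
Why: Lewis-acid cleavage of both aryl methyl ethers (bromide attacks the methyl group of the boron-complexed ether); it is done now because neither the alkene nor acetal protecting groups could survive it later, and aryl halides and the ketone are inert to it.

Step 10
Reactants: 14 1-(2-bromo-4,6-dihydroxy-3-iodophenyl)ethan-1-one
Product: 15 1-[2-bromo-3-iodo-4,6-bis(methoxymethoxy)phenyl]ethan-1-one
Conditions: NaH, MOMCl, DMF, 0 °C to rt
Reagents that add atoms: chloromethyl methyl ether, COCCl
Why: Williamson-type O-alkylation of both phenoxides; the strong base is chosen so that the hydroxyl hydrogen-bonded to the acetyl group is protected as well.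

Step 11
Reactants: 10 (5S,6R)-5-(iodomethyl)-7-(methoxymethoxy)-2,6-dimethylhept-2-ene; 15 1-[2-bromo-3-iodo-4,6-bis(methoxymethoxy)phenyl]ethan-1-one
Product: 17 1-{2-bromo-4,6-bis(methoxymethoxy)-3-[(2R,3R)-4-(methoxymethoxy)-3-methyl-2-(3-methylbut-2-en-1-yl)butyl]phenyl}ethan-1-one, via alkylzinc iodide 16 (not isolated)
Conditions: 10, Zn dust (BrCH2CH2Br, Me3SiCl activation), THF, 40 °C; then 15, Pd(OAc)2, SPhos, THF/DMA, 25–40 °C
Reagents that add atoms: none
Why: Negishi coupling: zinc inserts into the primary C–I bond without touching the remote alkene or the acetal, zerovalent palladium adds to the C–I bond of 15 much faster than to the C–Br bond, and the dialkylbiarylphosphine promotes transmetalation and reductive elimination at the doubly ortho-substituted arylpalladium ahead of β-hydride elimination; the methyl ketone is tolerated by the organozinc and no stereocenter is at a reacting carbon.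

Step 12
Reactants: 18 4-hydroxy-2-methoxybenzaldehyde
Product: 19 2-methoxy-4-(methoxymethoxy)benzaldehyde
Conditions: MOMCl, iPr2NEt, CH2Cl2, 0 °C to rt
Reagents that add atoms: chloromethyl methyl ether, COCCl
Why: O-alkylation of the acidic para-formyl phenol under amine base; masking the phenol keeps it from quenching the boron enolate in the next step.

Step 13
Reactants: 17 1-{2-bromo-4,6-bis(methoxymethoxy)-3-[(2R,3R)-4-(methoxymethoxy)-3-methyl-2-(3-methylbut-2-en-1-yl)butyl]phenyl}ethan-1-one; 19 2-methoxy-4-(methoxymethoxy)benzaldehyde
Product: 22 (S)-1-{2-bromo-4,6-bis(methoxymethoxy)-3-[(2R,3R)-4-(methoxymethoxy)-3-methyl-2-(3-methylbut-2-en-1-yl)butyl]phenyl}-3-hydroxy-3-[2-methoxy-4-(methoxymethoxy)phenyl]propan-1-one, via enol borinate 20 (not isolated), via borinate aldolate 21 (not isolated)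
Conditions: (+)-Ipc2BCl, Et3N, Et2O, −78 to 0 °C; then 19, −78 to −20 °C; H2O2, pH 7 buffer, MeOH, 0 °C
Reagents that add atoms: none
Why: Boron-mediated aldol addition with a chiral dialkylchloroborane: amine-assisted enolisation gives the enol diisopinocampheylborinate, which adds to the aldehyde through a cyclic six-membered transition state in which the isopinocampheyl groups differentiate the aldehyde faces, so that Si-face attack sets the (S)-carbinol at C2 by reagent control; the buffered oxidative work-up frees the β-hydroxy ketone without acid or base and so avoids dehydration.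

Step 14
Reactants: 22 (S)-1-{2-bromo-4,6-bis(methoxymethoxy)-3-[(2R,3R)-4-(methoxymethoxy)-3-methyl-2-(3-methylbut-2-en-1-yl)butyl]phenyl}-3-hydroxy-3-[2-methoxy-4-(methoxymethoxy)phenyl]propan-1-one
Product: 24 (1R,3S)-1-{2-bromo-4,6-bis(methoxymethoxy)-3-[(2R,3R)-4-(methoxymethoxy)-3-methyl-2-(3-methylbut-2-en-1-yl)butyl]phenyl}-3-[2-methoxy-4-(methoxymethoxy)phenyl]propane-1,3-diol, via diethylboron chelate 23 (not isolated)
Conditions: Et2BOMe, THF/MeOH (4:1), −78 °C; NaBH4, −78 °C; then H2O2, pH 7 buffer, 0 °C
Reagents that add atoms: none
Why: Narasaka–Prasad reduction: the boron chelate holds the β-hydroxy ketone in a six-membered half-chair with the ring B aryl group equatorial and external hydride attacks axially, so the new C4 carbinol (R) is set syn to C2 by 1,3-induction; the low temperature and neutral work-up protect the electron-rich benzylic carbinol.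

Step 15
Reactants: 24 (1R,3S)-1-{2-bromo-4,6-bis(methoxymethoxy)-3-[(2R,3R)-4-(methoxymethoxy)-3-methyl-2-(3-methylbut-2-en-1-yl)butyl]phenyl}-3-[2-methoxy-4-(methoxymethoxy)phenyl]propane-1,3-diol
Product: 25 (2S,4R)-2-[2-methoxy-4-(methoxymethoxy)phenyl]-5,7-bis(methoxymethoxy)-8-[(2R,3R)-4-(methoxymethoxy)-3-methyl-2-(3-methylbut-2-en-1-yl)butyl]-3,4-dihydro-2H-chromen-4-ol
Conditions: Pd(OAc)2 (5 mol %), 2-(di-tert-butylphosphino)-1,1'-binaphthyl (6 mol %), Cs2CO3, toluene, 80 °C
Reagents that add atoms: none
Why: Pd(OAc)2 is reduced in the flask to a zerovalent palladium–phosphine complex, which adds oxidatively to the C8a–Br bond; carbonate-assisted exchange of bromide for the C2 alkoxide gives a seven-membered aryl(alkoxo) complex of divalent palladium, and C–O reductive elimination forms the O1–C8a bond and regenerates the catalyst. The closest known reaction type is the palladium-catalysed intramolecular etherification of aryl bromides with secondary alcohols (Buchwald–Hartwig-type C–O coupling) that gives 2-substituted chromans without loss of configuration. Ring C is closed as a six-membered ring by C(sp2)–O reductive elimination from the seven-membered palladacycle, formally a 6-exo closure onto C8a with the C–Br bond as the exocyclic leaving bond. No stereocenter is created: C2 keeps its configuration because the C2–O bond is never broken, and C4 is a spectator, so the syn diol necessarily gives the 2,4-trans flavan-4-ol. The selectivity needed is between the two hydroxyls, and the substrate secures it by ring size, since the C4 oxygen could only close a four-membered ring and at most forms a reversible five-membered chelate. The bulky, electron-rich phosphine is chosen to speed reductive elimination past β-hydride elimination of the alkoxide and to permit oxidative addition at the doubly ortho-substituted carbon; the two alkoxy groups on ring A are meta to bromine and do not deactivate it. Carrying C4 as a carbinol means that the carbonate base meets no β-hydroxy ketone, so retro-aldol cleavage and dehydration cannot compete.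

Step 16
Reactants: 25 (2S,4R)-2-[2-methoxy-4-(methoxymethoxy)phenyl]-5,7-bis(methoxymethoxy)-8-[(2R,3R)-4-(methoxymethoxy)-3-methyl-2-(3-methylbut-2-en-1-yl)butyl]-3,4-dihydro-2H-chromen-4-ol
Product: 26 (S)-2-[2-methoxy-4-(methoxymethoxy)phenyl]-5,7-bis(methoxymethoxy)-8-[(2R,3R)-4-(methoxymethoxy)-3-methyl-2-(3-methylbut-2-en-1-yl)butyl]-2,3-dihydro-4H-chromen-4-one
Conditions: Dess–Martin periodinane, NaHCO3, CH2Cl2, 0 °C to rt
Reagents that add atoms: none
Why: Dess–Martin oxidation of the secondary benzylic alcohol by ligand exchange at hypervalent iodine and intramolecular deprotonation; the buffered, neutral conditions leave the alkene, the acetals and the C2 configuration untouched, and C4 loses its stereocenter as planned.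

Step 17
Reactants: 26 (S)-2-[2-methoxy-4-(methoxymethoxy)phenyl]-5,7-bis(methoxymethoxy)-8-[(2R,3R)-4-(methoxymethoxy)-3-methyl-2-(3-methylbut-2-en-1-yl)butyl]-2,3-dihydro-4H-chromen-4-one
Product: 27 (S)-5,7-dihydroxy-2-(4-hydroxy-2-methoxyphenyl)-8-[(2R,3R)-4-hydroxy-3-methyl-2-(3-methylbut-2-en-1-yl)butyl]-2,3-dihydro-4H-chromen-4-one
Conditions: HCl (2 M in MeOH), THF, 40 °C
Reagents that add atoms: none
Why: Acid-catalysed transacetalisation to methanol removes all four methoxymethyl groups (the three aryl acetals fast, the aliphatic one more slowly); dilute acid at moderate temperature is chosen to avoid addition to the trisubstituted alkene and opening of ring C, and the aryl methyl ether is inert.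

## Compound list

1 | (S)-3-bromo-2-methylpropan-1-ol | BrC[C@@H](C)CO | starting material
2 | (S)-1-bromo-3-(methoxymethoxy)-2-methylpropane | BrC[C@@H](C)COCOC | intermediate
3 | [(S)-3-(methoxymethoxy)-2-methylpropyl]magnesium bromide | Br[Mg]C[C@@H](C)COCOC | intermediate
4 | (R)-4-(methoxymethoxy)-3-methylbutanoic acid | OC(=O)C[C@@H](C)COCOC | intermediate
5 | (R)-4-(methoxymethoxy)-3-methylbutanoic pivalic anhydride | CC(C)(C)C(=O)OC(=O)C[C@@H](C)COCOC | intermediate
6 | (S)-4-benzyl-3-[(R)-4-(methoxymethoxy)-3-methylbutanoyl]oxazolidin-2-one | O=C(C[C@@H](C)COCOC)N1[C@@H](Cc2ccccc2)COC1=O | intermediate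
7 | sodium (Z)-enolate of 6 | [Na+].[O-]/C(=C\[C@@H](C)COCOC)N1[C@@H](Cc2ccccc2)COC1=O | intermediate
8 | (S)-4-benzyl-3-[(2S,3R)-4-(methoxymethoxy)-3-methyl-2-(3-methylbut-2-en-1-yl)butanoyl]oxazolidin-2-one | O=C([C@@H](CC=C(C)C)[C@@H](C)COCOC)N1[C@@H](Cc2ccccc2)COC1=O | intermediate
9 | (2S,3R)-4-(methoxymethoxy)-3-methyl-2-(3-methylbut-2-en-1-yl)butan-1-ol | OC[C@@H](CC=C(C)C)[C@@H](C)COCOC | intermediate
10 | (5S,6R)-5-(iodomethyl)-7-(methoxymethoxy)-2,6-dimethylhept-2-ene | IC[C@@H](CC=C(C)C)[C@@H](C)COCOC | intermediate
11 | 1-bromo-3,5-dimethoxybenzene | COc1cc(Br)cc(OC)c1 | starting material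
12 | 1-(2-bromo-4,6-dimethoxyphenyl)ethan-1-one | CC(=O)c1c(Br)cc(OC)cc1OC | intermediate
13 | 1-(2-bromo-3-iodo-4,6-dimethoxyphenyl)ethan-1-one | CC(=O)c1c(Br)c(I)c(OC)cc1OC | intermediate
14 | 1-(2-bromo-4,6-dihydroxy-3-iodophenyl)ethan-1-one | CC(=O)c1c(Br)c(I)c(O)cc1O | intermediate
15 | 1-[2-bromo-3-iodo-4,6-bis(methoxymethoxy)phenyl]ethan-1-one | CC(=O)c1c(Br)c(I)c(OCOC)cc1OCOC | intermediate
16 | [(2S,3R)-4-(methoxymethoxy)-3-methyl-2-(3-methylbut-2-en-1-yl)butyl]zinc iodide | I[Zn]C[C@@H](CC=C(C)C)[C@@H](C)COCOC | intermediate
17 | 1-{2-bromo-4,6-bis(methoxymethoxy)-3-[(2R,3R)-4-(methoxymethoxy)-3-methyl-2-(3-methylbut-2-en-1-yl)butyl]phenyl}ethan-1-one | CC(=O)c1c(Br)c(C[C@@H](CC=C(C)C)[C@@H](C)COCOC)c(OCOC)cc1OCOC | intermediate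
18 | 4-hydroxy-2-methoxybenzaldehyde | COc1cc(O)ccc1C=O | starting material
19 | 2-methoxy-4-(methoxymethoxy)benzaldehyde | COc1cc(OCOC)ccc1C=O | intermediate
20 | enol bis[(+)-isopinocampheyl]borinate of 17 | C=C(OB([C@H]1C[C@H]2C[C@@H]([C@@H]1C)C2(C)C)[C@H]1C[C@H]2C[C@@H]([C@@H]1C)C2(C)C)c1c(Br)c(C[C@@H](CC=C(C)C)[C@@H](C)COCOC)c(OCOC)cc1OCOC | intermediate
21 | O-bis[(+)-isopinocampheyl]boryl derivative of 22 (borinate aldolate) | COc1cc(OCOC)ccc1[C@@H](OB([C@H]2C[C@H]3C[C@@H]([C@@H]2C)C3(C)C)[C@H]2C[C@H]3C[C@@H]([C@@H]2C)C3(C)C)CC(=O)c1c(Br)c(C[C@@H](CC=C(C)C)[C@@H](C)COCOC)c(OCOC)cc1OCOC | intermediate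
22 | (S)-1-{2-bromo-4,6-bis(methoxymethoxy)-3-[(2R,3R)-4-(methoxymethoxy)-3-methyl-2-(3-methylbut-2-en-1-yl)butyl]phenyl}-3-hydroxy-3-[2-methoxy-4-(methoxymethoxy)phenyl]propan-1-one | COc1cc(OCOC)ccc1[C@@H](O)CC(=O)c1c(OCOC)cc(OCOC)c(C[C@@H](CC=C(C)C)[C@@H](C)COCOC)c1Br | intermediate
23 | O-diethylboryl derivative of 22 (boron chelate, ketone oxygen coordinated to boron) | COc1cc(OCOC)ccc1[C@@H](OB(CC)CC)CC(=O)c1c(OCOC)cc(OCOC)c(C[C@@H](CC=C(C)C)[C@@H](C)COCOC)c1Br | intermediate
24 | (1R,3S)-1-{2-bromo-4,6-bis(methoxymethoxy)-3-[(2R,3R)-4-(methoxymethoxy)-3-methyl-2-(3-methylbut-2-en-1-yl)butyl]phenyl}-3-[2-methoxy-4-(methoxymethoxy)phenyl]propane-1,3-diol (syn diol) | COc1cc(OCOC)ccc1[C@@H](O)C[C@@H](O)c1c(OCOC)cc(OCOC)c(C[C@@H](CC=C(C)C)[C@@H](C)COCOC)c1Br | intermediate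
25 | (2S,4R)-2-[2-methoxy-4-(methoxymethoxy)phenyl]-5,7-bis(methoxymethoxy)-8-[(2R,3R)-4-(methoxymethoxy)-3-methyl-2-(3-methylbut-2-en-1-yl)butyl]-3,4-dihydro-2H-chromen-4-ol (2,4-trans) | COc1cc(OCOC)ccc1[C@@H]1C[C@@H](O)c2c(OCOC)cc(OCOC)c(C[C@@H](CC=C(C)C)[C@@H](C)COCOC)c2O1 | intermediate
26 | (S)-2-[2-methoxy-4-(methoxymethoxy)phenyl]-5,7-bis(methoxymethoxy)-8-[(2R,3R)-4-(methoxymethoxy)-3-methyl-2-(3-methylbut-2-en-1-yl)butyl]-2,3-dihydro-4H-chromen-4-one | COc1cc(OCOC)ccc1[C@@H]1CC(=O)c2c(OCOC)cc(OCOC)c(C[C@@H](CC=C(C)C)[C@@H](C)COCOC)c2O1 | intermediate
27 | (S)-5,7-dihydroxy-2-(4-hydroxy-2-methoxyphenyl)-8-[(2R,3R)-4-hydroxy-3-methyl-2-(3-methylbut-2-en-1-yl)butyl]-2,3-dihydro-4H-chromen-4-one | COc1cc(O)ccc1[C@@H]1CC(=O)c2c(O)cc(O)c(C[C@@H](CC=C(C)C)[C@@H](C)CO)c2O1 | target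

## Step count and least certain steps

Total: 17 steps. Longest linear sequence: 12 steps (steps 1 to 6, 11, 13 to 17).

**Step 15 (key step).** Oxidative addition at the doubly ortho-substituted C–Br bond may be slow. The palladium alkoxide may undergo β-hydride elimination, which oxidises a carbinol and reduces the C–Br bond to C–H. The nearer C4 alkoxide may hold palladium in a five-membered chelate and stall turnover. The fallback masks the C4 hydroxyl; it sets out from 24 and returns at 25. Both hydroxyls are silylated (Et3SiOTf, 2,6-lutidine, CH2Cl2, −78 °C) to the bis(triethylsilyl) ether of 24 F1. The silyl ether on the less hindered ring B carbinol is removed selectively (HF·pyridine, pyridine, THF, 0 °C) to give the C4-mono(triethylsilyl) ether of 24 F2, in which only the C2 hydroxyl is free. The same palladium-catalysed etherification then gives the 4-O-triethylsilyl ether of 25 F3, and Bu4NF in THF releases 25.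

**Step 13.** Facial discrimination by the isopinocampheyl groups may be incomplete for an unsubstituted methyl ketone enolate, so that the C2 epimer is carried on as a diastereomer that the remote side-chain centers make hard to remove. Addition to the electron-rich aldehyde may also be slow. The fallback sets the C2 oxygen by asymmetric epoxidation; it sets out from 17 and 19 and returns at 22. Claisen–Schmidt condensation (KOH, EtOH, rt) gives the (E)-chalcone F4. Juliá–Colonna epoxidation (poly-D-leucine, urea–H2O2, DBU, THF) gives the (2S,3R)-epoxy ketone F5. SmI2 (THF/MeOH, −78 °C) then cleaves the Cα–O bond reductively and gives 22 with the Cβ–O bond, the future C2–O1 bond, untouched.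

**Step 11.** Transmetalation and reductive elimination at an arylpalladium flanked by bromine and an acetal may be slow enough for β-hydride elimination of the alkyl group or protodeiodination to compete. Forcing conditions could erode the iodine-over-bromine selectivity. The fallback changes the nucleophile to a borate; it sets out from 10 and returns at 17. Lithium–iodine exchange (t-BuLi, Et2O, −78 °C) and trapping with B-methoxy-9-BBN give the lithium alkyl(methoxy)borate F6, which is coupled with 15 in a Suzuki–Miyaura reaction (PdCl2(dppf), K3PO4, DMF/H2O, rt to 50 °C).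

**Step 8.** Iodination may go partly to the position between the two methoxy groups, or to the enol of the ketone, and give regioisomer mixtures. The fallback reverses the order of the two aromatic substitutions; it sets out from 11 and returns at 13. Iodination of 11 (NIS, MeCN), where the two reactive positions are equivalent, gives 1-bromo-2-iodo-3,5-dimethoxybenzene F7. Friedel–Crafts acetylation with a milder Lewis acid (AcCl, SnCl4, CH2Cl2, −20 °C) then goes to the one remaining position para to a methoxy group.

**Step 17.** The aliphatic acetal leaves more slowly than the aryl acetals. Prolonged protic acid risks addition of methanol or HCl across the trisubstituted alkene and reversible opening of the C2–O1 bond with loss of configuration at C2. The fallback replaces protic solvolysis by aprotic bromoborane cleavage; it sets out from 26 and returns at 27. Me2BBr in CH2Cl2 at −78 °C converts each acetal into a bromomethyl ether, which is hydrolysed on work-up with aqueous NaHCO3; no new isolated compound arises.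

## Further compounds

F1 | step 15 | bis(triethylsilyl) ether of 24 | COc1cc(OCOC)ccc1[C@@H](O[Si](CC)(CC)CC)C[C@@H](O[Si](CC)(CC)CC)c1c(OCOC)cc(OCOC)c(C[C@@H](CC=C(C)C)[C@@H](C)COCOC)c1Br
F2 | step 15 | C4-mono(triethylsilyl) ether of 24 (free hydroxyl on the ring B carbinol) | COc1cc(OCOC)ccc1[C@@H](O)C[C@@H](O[Si](CC)(CC)CC)c1c(OCOC)cc(OCOC)c(C[C@@H](CC=C(C)C)[C@@H](C)COCOC)c1Br
F3 | step 15 | 4-O-triethylsilyl ether of 25 | COc1cc(OCOC)ccc1[C@@H]1C[C@@H](O[Si](CC)(CC)CC)c2c(OCOC)cc(OCOC)c(C[C@@H](CC=C(C)C)[C@@H](C)COCOC)c2O1
F4 | step 13 | (E)-1-{2-bromo-4,6-bis(methoxymethoxy)-3-[(2R,3R)-4-(methoxymethoxy)-3-methyl-2-(3-methylbut-2-en-1-yl)butyl]phenyl}-3-[2-methoxy-4-(methoxymethoxy)phenyl]prop-2-en-1-one | COc1cc(OCOC)ccc1/C=C/C(=O)c1c(OCOC)cc(OCOC)c(C[C@@H](CC=C(C)C)[C@@H](C)COCOC)c1Br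
F5 | step 13 | {2-bromo-4,6-bis(methoxymethoxy)-3-[(2R,3R)-4-(methoxymethoxy)-3-methyl-2-(3-methylbut-2-en-1-yl)butyl]phenyl}{(2S,3R)-3-[2-methoxy-4-(methoxymethoxy)phenyl]oxiran-2-yl}methanone | COc1cc(OCOC)ccc1[C@H]1O[C@@H]1C(=O)c1c(OCOC)cc(OCOC)c(C[C@@H](CC=C(C)C)[C@@H](C)COCOC)c1Br
F6 | step 11 | lithium B-methoxy-B-[(2S,3R)-4-(methoxymethoxy)-3-methyl-2-(3-methylbut-2-en-1-yl)butyl]-9-borabicyclo[3.3.1]nonan-9-uide | [Li+].CO[B-]1(C[C@@H](CC=C(C)C)[C@@H](C)COCOC)C2CCCC1CCC2
F7 | step 8 | 1-bromo-2-iodo-3,5-dimethoxybenzene | COc1cc(OC)c(I)c(Br)c1
F0 | step 17 | none | none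
A1 | alternative 1 | 5-ethoxy-2-[(2R,3R)-4-(methoxymethoxy)-3-methyl-2-(3-methylbut-2-en-1-yl)butyl]-3-(triisopropylsilyloxy)phenol | CCOc1cc(O)c(C[C@@H](CC=C(C)C)[C@@H](C)COCOC)c(O[Si](C(C)C)(C(C)C)C(C)C)c1
A2 | alternative 1 | triisopropyl{[(4R,5R)-6-(methoxymethoxy)-5-methyl-4-(3-methylbut-2-en-1-yl)hex-1-yn-1-yl]oxy}silane | CC(C)[Si](OC#CC[C@@H](CC=C(C)C)[C@@H](C)COCOC)(C(C)C)C(C)C
A3 | alternative 1 | 3-ethoxycyclobut-2-en-1-one | CCOC1=CC(=O)C1
A4 | alternative 2 | (S)-5,7-dihydroxy-2-[2-methoxy-4-(methoxymethoxy)phenyl]-8-[(2R,3R)-4-(methoxymethoxy)-3-methyl-2-(3-methylbut-2-en-1-yl)butyl]-2,3-dihydro-4H-chromen-4-one | COc1cc(OCOC)ccc1[C@@H]1CC(=O)c2c(O)cc(O)c(C[C@@H](CC=C(C)C)[C@@H](C)COCOC)c2O1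
A5 | alternative 2 | (S)-5-bromo-2-[2-methoxy-4-(methoxymethoxy)phenyl]-2,3-dihydro-4H-pyran-4-one | COc1cc(OCOC)ccc1[C@@H]1CC(=O)C(Br)=CO1
A6 | alternative 2 | (6R,7R)-1-methoxy-8-(methoxymethoxy)-7-methyl-6-(3-methylbut-2-en-1-yl)-1,3-bis(trimethylsilyloxy)octa-1,3-diene | COC(O[Si](C)(C)C)=CC(O[Si](C)(C)C)=CC[C@@H](CC=C(C)C)[C@@H](C)COCOC
A7 | alternative 3 | (S)-2-[2-methoxy-4-(methoxymethoxy)phenyl]-5,7-bis(methoxymethoxy)-8-[(2R,3R)-4-(methoxymethoxy)-3-methyl-2-(3-methylbut-2-en-1-yl)butyl]-2,3-dihydro-4H-chromen-4-one (identical with 26) | COc1cc(OCOC)ccc1[C@@H]1CC(=O)c2c(OCOC)cc(OCOC)c(C[C@@H](CC=C(C)C)[C@@H](C)COCOC)c2O1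
A8 | alternative 3 | 3,5-bis(methoxymethoxy)-2-[(2R,3R)-4-(methoxymethoxy)-3-methyl-2-(3-methylbut-2-en-1-yl)butyl]-6-(trimethylsilyl)phenyl trifluoromethanesulfonate | C[Si](C)(C)c1c(OCOC)cc(OCOC)c(C[C@@H](CC=C(C)C)[C@@H](C)COCOC)c1OS(=O)(=O)C(F)(F)F
A9 | alternative 3 | methyl (S)-3-hydroxy-3-[2-methoxy-4-(methoxymethoxy)phenyl]propanoate | COc1cc(OCOC)ccc1[C@@H](O)CC(=O)OC
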